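Dibefurin is the centrosymmetric double-aldol dimer of 4-hydroxy-7-methyl-1,3-dihydro-2-benzofuran-5,6-dione, so the plan rests on that monomer. Its oxolane ring (O2, C1H2, C3H2, C3a, C7a) is made by contraction, not closure: irradiation of the six-membered (E)-3-diazo-5-ethylideneoxan-4-one expels the ketone carbon from the ring (Wolff shift), and the resulting exocyclic vinylketene is trapped by ethoxyethyne in a [2+2]/4π/6π benzannulation. This exploits the chain C6(=O)–C7(Me)=C7a–C3a of each half: the expelled carbon becomes C6, so one operation builds the oxolane and the carbocycle around it. Ortho-oxidation, ether hydrolysis and spontaneous dimerisation then give the target.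

Key step: step 3

Remark: each half of the target is numbered as a 1,3-dihydro-2-benzofuran (C1, O2, C3, C3a, C4–C7, C7a); compounds 12–15 and the fallback compounds derived from them are named with this numbering kept fixed, and ethoxyethyne is taken as the commercial solution in hexanes.

Step 1
Reactants: 1 oxan-4-one (tetrahydro-4H-pyran-4-one); 2 acetaldehyde
Product: 5 (E)-3-ethylideneoxan-4-one (methyl anti to the carbonyl), via lithium aldolate 3 (not isolated), via mesylate 4 (not isolated)
Conditions: LiN(SiMe3)2, THF, −78 °C; MeCHO; MsCl, −78 → 0 °C; DBU, rt
Reagents that add atoms: none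
Why: The kinetic lithium enolate of the symmetrical ketone should add to acetaldehyde (directed aldol), and mesylation of the aldolate followed by E1cB elimination with DBU should give the conjugated enone (aldol condensation), the E isomer being the thermodynamically favoured one.

Step 2
Reactants: 5 (E)-3-ethylideneoxan-4-one
Product: 7 (E)-3-diazo-5-ethylideneoxan-4-one, via trifluoroacetyl ketone 6 (not isolated)
Conditions: LiN(SiMe3)2, THF, −78 °C; CF3CO2CH2CF3; aq. HCl; then MsN3, Et3N, H2O, MeCN, rt
Reagents that add atoms: methanesulfonyl azide, CS(=O)(=O)N=[N+]=[N-]
Why: Detrifluoroacetylative diazo transfer (a Regitz-type diazo transfer): the base should deprotonate the only sp3 α-carbon (C5) kinetically, Claisen trifluoroacetylation activates it, and the azide transfers N2 with loss of the trifluoroacetyl group as the sulfonamide, a sequence established for α'-diazo-α,β-enones.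

Step 3
Reactants: 7 (E)-3-diazo-5-ethylideneoxan-4-one; 8 ethoxyethyne
Product: 13 4-ethoxy-7-methyl-1,3-dihydro-2-benzofuran-6-ol, via vinylketene 9 (not isolated), via spirocyclobutenone 10 (not isolated), via dienylketene 11 (not isolated), via cyclohexadienone 12 (not isolated)
Conditions: hν (300 nm), 8 (3 equiv), ClCH2CH2Cl, rt; then 80 °C, sealed tube
Reagents that add atoms: none
Why: Proposed new method: direct irradiation of the ring-locked s-Z diazoketone 7 should expel N2 with 1,2-shift of the alkenyl carbon C5 from the carbonyl carbon C4 to C3 (Wolff rearrangement), which turns C4 into an exocyclic ketene carbon and leaves the five-membered oxolane of vinylketene 9; regioselective [2+2] addition of ethoxyethyne (its CH carbon to the ketene carbonyl carbon) gives spirocyclobutenone 10, 4π electrocyclic opening on heating gives dienylketene 11, and 6π electrocyclization onto the ethylidene carbon followed by enolization of 12 gives phenol 13. The closest known reaction type is the Danheiser benzannulation of acyclic α'-diazo-α,β-enones with ynol ethers, combined with the classical ring-contracting Wolff rearrangement of cyclic 2-diazoketones; not yet shown is the endocyclic diazo carbon that merges both in one substrate. The oxolane closes by ring contraction (1,2-carbon shift, six to five atoms) and the benzene ring by thermal disrotatory 6π electrocyclization after the [2+2]/4π relay. No stereocentre results; the E geometry of the ethylidene group is carried through the shift with retention and points the methyl group away from the cyclizing terminus. The step needs Wolff shift in preference to 1,2-hydride shift from C2–H (secured by the s-Z geometry enforced by the ring and by metal-free photolysis), ethoxy meta to the new hydroxyl (secured by the polarization of the ynol ether) and the cyclizable cis-dienylketene (secured by reversible opening of 10, which funnels both rotamers through 11).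

Step 4
Reactants: 13 4-ethoxy-7-methyl-1,3-dihydro-2-benzofuran-6-ol
Product: 14 4-ethoxy-7-methyl-1,3-dihydro-2-benzofuran-5,6-dione
Conditions: IBX, DMF, rt
Reagents that add atoms: 2-iodoxybenzoic acid (IBX), O=C1OI(=O)(O)c2ccccc12
Why: IBX ortho-oxidation of an electron-rich phenol: the phenol should exchange onto pentavalent iodine and receive oxygen intramolecularly at C5, the only unsubstituted ortho carbon, before the iodine departs as 2-iodobenzoic acid, which gives the o-quinone without touching the benzylic ether carbons.

Step 5
Reactants: 14 4-ethoxy-7-methyl-1,3-dihydro-2-benzofuran-5,6-dione (two molecules)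
Product: 16 dibefurin, via hydroxy-o-quinone 15 (not isolated)
Conditions: HCl (cat.), THF/H2O, rt; then aq. NaHCO3 (pH 8), MeCN, rt, argon
Reagents that add atoms: water, O
Why: Acid-catalysed addition–elimination of water at C4 should hydrolyse the doubly vinylogous ethyl ester to the vinylogous acid 15, whose enolate at pH 8 adds through C3a to the C5 ketone of a second molecule and is closed by the mirror-image aldol (double aldol, formal [3+3] dimerisation); the four quaternary stereocentres are set together by the only strain-free approach of the two flat monomers, head-to-tail across an inversion centre, the path by which the natural product is thought to arise.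

Compound list
1 | oxan-4-one (tetrahydro-4H-pyran-4-one) | O=C1CCOCC1 | starting material
2 | acetaldehyde | CC=O | starting material
3 | lithium aldolate of 3-(1-hydroxyethyl)oxan-4-one (diastereomer mixture) | CC([O-])C1COCCC1=O.[Li+] | intermediate
4 | 1-(4-oxooxan-3-yl)ethyl methanesulfonate (diastereomer mixture) | CC(OS(C)(=O)=O)C1COCCC1=O | intermediate
5 | (E)-3-ethylideneoxan-4-one | C/C=C1/C(=O)CCOC1 | intermediate
6 | (E)-3-ethylidene-5-(trifluoroacetyl)oxan-4-one (racemic) | C/C=C1/C(=O)C(C(=O)C(F)(F)F)COC1 | intermediate
7 | (E)-3-diazo-5-ethylideneoxan-4-one | C/C=C1/C(=O)C(=[N+]=[N-])COC1 | intermediate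
8 | ethoxyethyne | CCOC#C | starting material
9 | (Z)-(4-ethylideneoxolan-3-ylidene)methanone (vinylketene; methyl anti to the ketene-bearing carbon) | C/C=C1/C(=C=O)COC1 | intermediate
10 | (8Z)-3-ethoxy-8-ethylidene-6-oxaspiro[3.4]oct-2-en-1-one (racemic) | C/C=C1/C2(COC1)C(=O)C=C2OCC | intermediate
11 | 3-ethoxy-3-(4-ethylideneoxolan-3-ylidene)prop-1-en-1-one (dienylketene; ketenyl group cis to the ethylidene-bearing ring carbon, methyl outward) | O=C=C/C(OCC)=C1\C(=C\C)COC1 | intermediate
12 | 4-ethoxy-7-methyl-1,7-dihydro-2-benzofuran-6(3H)-one (racemic) | CCOC1=CC(=O)C(C)C2=C1COC2 | intermediate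
13 | 4-ethoxy-7-methyl-1,3-dihydro-2-benzofuran-6-ol | CCOc1cc(O)c(C)c2COCc12 | intermediate
14 | 4-ethoxy-7-methyl-1,3-dihydro-2-benzofuran-5,6-dione | CCOC1=C2COCC2=C(C)C(=O)C1=O | intermediate
15 | 4-hydroxy-7-methyl-1,3-dihydro-2-benzofuran-5,6-dione | CC1=C2COCC2=C(O)C(=O)C1=O | intermediate
16 | dibefurin (centrosymmetric meso dimer) | CC1=C2COC[C@]23C(=O)[C@](O)(C1=O)[C@@]12COCC1=C(C)C(=O)[C@]3(O)C2=O | target

Total step count: 5
Longest linear sequence: 5 steps (1 → 5 → 7 → 13 → 14 → 16)

Steps most likely to fail

Step 3 (proposed new method). The excited diazoketone may undergo 1,2-hydride shift instead of the Wolff shift. The ethylidene group may photoisomerise, which would open a 1,5-hydrogen shift of the ketene. The ketene may also dimerise before the [2+2] addition. The fallback sets out from 7 and returns at 13, and separates the ring contraction from the benzannulation with known reactions. Irradiation of 7 in methanol (300 nm) traps the ring-contracted ketene as methyl (Z)-4-ethylideneoxolane-3-carboxylate F1. LiOH in THF/H2O gives (Z)-4-ethylideneoxolane-3-carboxylic acid F2. (COCl)2 and catalytic DMF give (Z)-4-ethylideneoxolane-3-carbonyl chloride F3. Slow addition of Et3N to F3 and 8 in CH2Cl2 in the dark regenerates ketene 9 by dehydrochlorination. Ketene 9 is captured as 10, which is converted to 13 in toluene at 110 °C.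

Step 5. Hydrolysis of the hindered doubly vinylogous ester may be slower than tautomerisation of the o-quinone to quinone methides and their oligomerisation, so the dimerisable enolate would never build up. The fallback sets out from 14 and returns at 16. It breaks the O–ethyl bond instead of the C4–O bond and uses no water. Anhydrous MgI2 in toluene/Et2O (rt to 50 °C) chelates O4 and the C5 carbonyl and dealkylates by SN2 attack of iodide at the ethyl carbon. This gives magnesium bis(7-methyl-5,6-dioxo-1,3,5,6-tetrahydro-2-benzofuran-4-olate) F4, the enolate of 15. Partition into MeCN/aq. NaHCO3 then lets the double aldol run to 16.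

Step 4. Oxygen may be delivered to the methyl-bearing ortho carbon (o-quinol formation), or the electron-rich product may be oxidised further or tautomerise under the reaction conditions. The fallback sets out from 13 and returns at 14, and installs the C5 oxygen through a carbon substituent. Magnesium-mediated ortho-formylation (MgCl2, Et3N, paraformaldehyde, MeCN, reflux) gives 4-ethoxy-6-hydroxy-7-methyl-1,3-dihydro-2-benzofuran-5-carbaldehyde F5. Dakin oxidation (H2O2, NaOH, 0 °C) gives 4-ethoxy-7-methyl-1,3-dihydro-2-benzofuran-5,6-diol F6. Ag2O in Et2O oxidises the catechol to 14.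

Further compounds
F1 | step 3 | methyl (Z)-4-ethylideneoxolane-3-carboxylate (racemic) | C/C=C1/C(C(=O)OC)COC1
F2 | step 3 | (Z)-4-ethylideneoxolane-3-carboxylic acid (racemic) | C/C=C1/C(C(=O)O)COC1
F3 | step 3 | (Z)-4-ethylideneoxolane-3-carbonyl chloride (racemic) | C/C=C1/C(C(=O)Cl)COC1
F4 | step 5 | magnesium bis(7-methyl-5,6-dioxo-1,3,5,6-tetrahydro-2-benzofuran-4-olate) | CC1=C2COCC2=C([O-])C(=O)C1=O.CC1=C2COCC2=C([O-])C(=O)C1=O.[Mg+2]
F5 | step 4 | 4-ethoxy-6-hydroxy-7-methyl-1,3-dihydro-2-benzofuran-5-carbaldehyde | CCOc1c(C=O)c(O)c(C)c2COCc12
F6 | step 4 | 4-ethoxy-7-methyl-1,3-dihydro-2-benzofuran-5,6-diol | CCOc1c(O)c(O)c(C)c2COCc12
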